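**Strategy.** Each outer 4,4-dimethylcyclohexane-1,3,5-trione ring is cut at two bonds, C-5–C-6 and C-1–C-2 (C-1 carries the CH2 bridge, C-3 the two methyls, C-6 is the C=O), which leads back to an aryl δ-lactone on the central ring and methyl 2,2-dimethylacetoacetate. The key step works at both ends of the mirror-symmetric core at once: the ketone enolate opens the two temporary lactones (Claisen) and a dianion Dieckmann closure then forms both outer rings, the last rings made, and frees the phenols. It exploits the phenolic oxygens ortho to the bridges and the quaternary C-3, which leaves one enolisable methyl and a non-enolisable ester. The two outer butanoyl groups are added last.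

Key step: step 2

Remark: the target has no stereocentre and no stereogenic double bond, so it is achiral and needs no stereocontrol; it is drawn as the enol tautomer of the given SMILES.

Remark: compound 3 is drawn as the bis-lactone that keeps the hydrogen-bonded OH next to the butanoyl group; the other lactone regioisomer would give the same compound 5 in step 2, because both aryl ester C–O bonds are cleaved there.

Step 1
Reactants: 1 1-(2,4,6-trihydroxyphenyl)butan-1-one; 2 acrylic acid (two molecules incorporated)
Product: 3 6-butanoyl-5-hydroxy-3,4,9,10-tetrahydro-2H,8H-pyrano[2,3-f]chromene-2,8-dione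
Conditions: 2 (4 equiv), Amberlyst-15, toluene, reflux, Dean–Stark
Reagents that add atoms: none
Why: Acid-catalysed conjugate C-alkylation (Friedel–Crafts-type hydroarylation of acrylic acid) at the two free, strongly activated ring carbons, followed by lactonisation onto a neighbouring phenol, is the known route from phloroglucinols to 3,4-dihydrocoumarins, and removal of water should drive both lactone closures.

Step 2
Reactants: 3 6-butanoyl-5-hydroxy-3,4,9,10-tetrahydro-2H,8H-pyrano[2,3-f]chromene-2,8-dione; 4 methyl 2,2-dimethyl-3-oxobutanoate (two molecules incorporated)
Product: 6 1-[3,5-bis[(2,4-dihydroxy-3,3-dimethyl-6-oxocyclohexa-1,4-dien-1-yl)methyl]-2,4,6-trihydroxyphenyl]butan-1-one, via ring-opened bis(β-diketo ester) 5 (not isolated)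
Conditions: 4 (5 equiv), LDA (5 equiv), THF, −78 °C; add 3, −78 → −20 °C; then LDA (8 equiv), −78 °C → rt; 1 M HCl
Reagents that add atoms: none
Why: The lithium enolate of 4, which can form only at the acetyl CH3 because C-2 is quaternary, should add to each aryl lactone carbonyl and expel the phenoxide (crossed Claisen acylation of a ketone enolate by a lactone, forming C-5–C-6), giving the lithium β-diketonates of 5. The second portion of LDA should then remove a proton from the only α′-CH2 of each diketonate (the other flank is the CMe2 carbon), and the terminal carbanion of this 1,3-dianion attacks the non-enolisable methyl ester in a Dieckmann condensation (forming C-1–C-2), so that each of the two outer rings closes in the 6-(enolendo)-exo-trig mode with loss of methoxide. The closest known reactions are the acylation of ketone enolates by lactones, the γ-functionalisation of β-diketone dianions, and the Dieckmann closure of 2,2-dialkyl-3,5-dioxo esters to filicinic- and syncarpic-acid-type triones. No stereocentre is formed. The step needs C- over O-acylation in the ring closure and attack by the bridge-side carbon only: the quaternary carbon leaves no other enolisable position, O-acylation would give an enol lactone that methoxide reopens, and C-acylation becomes irreversible once the new β-triketone is deprotonated. The butanoyl ketone of the central ring should stay untouched because the three neighbouring phenoxides make it a poor electrophile and a poor carbon acid.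

Step 3
Reactants: 6 1-[3,5-bis[(2,4-dihydroxy-3,3-dimethyl-6-oxocyclohexa-1,4-dien-1-yl)methyl]-2,4,6-trihydroxyphenyl]butan-1-one; 7 butanoic acid (two molecules incorporated)
Product: 8 1-[3,5-bis[(5-butanoyl-2,4-dihydroxy-3,3-dimethyl-6-oxocyclohexa-1,4-dien-1-yl)methyl]-2,4,6-trihydroxyphenyl]butan-1-one (target)
Conditions: 7 (2.2 equiv), DCC (2.2 equiv), DMAP (3 equiv), CH2Cl2, 0 °C → rt; 1 M HCl wash
Reagents that add atoms: none
Why: Steglich-type O-acylation of the strongly acidic enols of the two β-triketone rings followed by DMAP-mediated O→C acyl migration (the known one-pot C-acylation of cyclic 1,3-diones with a carboxylic acid, DCC and DMAP) should place a butanoyl group on C-5 of each outer ring, the only unsubstituted position in the molecule that lies between two carbonyl groups.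

**Compound list**

1 | 1-(2,4,6-trihydroxyphenyl)butan-1-one | CCCC(=O)c1c(O)cc(O)cc1O | starting material
2 | acrylic acid | C=CC(=O)O | starting material
3 | 6-butanoyl-5-hydroxy-3,4,9,10-tetrahydro-2H,8H-pyrano[2,3-f]chromene-2,8-dione | CCCC(=O)c1c(O)c2CCC(=O)Oc2c2CCC(=O)Oc12 | intermediate
4 | methyl 2,2-dimethyl-3-oxobutanoate | CC(=O)C(C)(C)C(=O)OC | starting material
5 | dimethyl 7,7′-(5-butanoyl-2,4,6-trihydroxy-1,3-phenylene)bis(2,2-dimethyl-3,5-dioxoheptanoate) | CCCC(=O)c1c(O)c(CCC(=O)CC(=O)C(C)(C)C(=O)OC)c(O)c(CCC(=O)CC(=O)C(C)(C)C(=O)OC)c1O | intermediate
6 | 1-[3,5-bis[(2,4-dihydroxy-3,3-dimethyl-6-oxocyclohexa-1,4-dien-1-yl)methyl]-2,4,6-trihydroxyphenyl]butan-1-one | CCCC(=O)c1c(O)c(CC2=C(O)C(C)(C)C(O)=CC2=O)c(O)c(CC2=C(O)C(C)(C)C(O)=CC2=O)c1O | intermediate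
7 | butanoic acid | CCCC(=O)O | starting material
8 | 1-[3,5-bis[(5-butanoyl-2,4-dihydroxy-3,3-dimethyl-6-oxocyclohexa-1,4-dien-1-yl)methyl]-2,4,6-trihydroxyphenyl]butan-1-one | CCCC(=O)C1=C(O)C(C)(C)C(O)=C(Cc2c(O)c(CC3=C(O)C(C)(C)C(O)=C(C(=O)CCC)C3=O)c(O)c(C(=O)CCC)c2O)C1=O | target

**Step count and risks**

Total steps: 3. Longest linear sequence: 3 (1 → 3 → 6 → 8).

Steps most likely to fail, most risky first:

Step 2. The ketone enolate may act as a base toward the lactone α-CH2 groups instead of as a nucleophile, so that the aryl ester enolates fragment, and the polyanion may leave solution before the second deprotonation. The fallback sets out from 3. Both lactones are opened with N,O-dimethylhydroxylamine hydrochloride and Me3Al to give 3,3′-(5-butanoyl-2,4,6-trihydroxy-1,3-phenylene)bis(N-methoxy-N-methylpropanamide) F1, which has no activated ester left to enolise or fragment. The lithium enolate of 4 is then acylated by this Weinreb amide, which comes back to the route at 5. Compound 5 is isolated and the two rings are closed in a separate Dieckmann operation (LDA, THF) to give 6.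

Step 3. Acyl transfer to the three phenolic oxygens may compete with O-acylation of the enols and the O→C shift, and the basic medium may start retro-Michael scrambling of the methylene bridges. The fallback sets out from 6 and uses Lewis-acid Friedel–Crafts C-acylation (butanoyl chloride, AlCl3, nitrobenzene), the classical way from filicinic acid to its acyl derivatives. The phenols are tied up as aluminium phenoxides and only the enol carbon C-5 of each outer ring is nucleophilic. It returns directly at 8 and makes no new compound (F0).

Step 1. Acrylic acid may acylate the ring instead of alkylating it (chromanone formation) or oligomerise, and the second annulation on the deactivated ring may stall. The fallback sets out from 1 with a two-fold Pechmann condensation with propiolic acid (H2SO4) to give 6-butanoyl-5-hydroxy-2H,8H-pyrano[2,3-f]chromene-2,8-dione F2. Hydrogenation of its two C3=C4 bonds (H2, Pd/C, EtOAc) comes back to the route at 3.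

Further compounds
F1 | step 2 | 3,3′-(5-butanoyl-2,4,6-trihydroxy-1,3-phenylene)bis(N-methoxy-N-methylpropanamide) | CCCC(=O)c1c(O)c(CCC(=O)N(C)OC)c(O)c(CCC(=O)N(C)OC)c1O
F2 | step 1 | 6-butanoyl-5-hydroxy-2H,8H-pyrano[2,3-f]chromene-2,8-dione | CCCC(=O)c1c(O)c2ccc(=O)oc2c2ccc(=O)oc12
F0 | step 3 | none | none
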